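The amounts come first: 0.014 M of solid substrate stands against 1.4 µM of enzyme, and each enzyme can die on one molecule of product.

solid substrate 0.014 M; enzyme 1.4 µM; time 15 d

    starting material + enzyme → product + enzyme, rate k1*[starting material]^1.5*[enzyme]/(1 + ([starting material]/Kh1)^1.5) (Kh1 = 2.0 mM, k1 = 19000 M⁻¹·⁵ s⁻¹)
    enzyme + product → spent catalyst (k2 = 78 M⁻¹ h⁻¹)
    solid substrate ⇌ starting material, rate k3*(cs3 - [starting material]) while solid is left; crystals form when [starting material] > cs3 (cs3 = 3.3 mM, k3 = 0.11 h⁻¹)

- as a solid, counted per litre of solution: solid substrate
- at the start none of the solid substrate is in solution
- what has only dissolved of solid substrate counts as not reacted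
- starting material means what is dissolved; the solid is not counted in it
- run time (flask): 15 d

1. part of the solid substrate that has turned into other species by 15 d (what has only dissolved does not count)
2. how much product there is at 15 d, in percent of the solid substrate charged
3. how much starting material there is at 15 d, in percent of the solid substrate charged

Dissolution delivers at most 0.363 mM h⁻¹. The charged enzyme, with [starting material] at solubility, could use 5.82 mM h⁻¹. That ratio is 16.0, and the enzyme is faster, so I take dissolution as the rate-limiting step at first. [product] then grows steadily with time, and the logarithm of the fall in [enzyme] grows as 78 M⁻¹ h⁻¹ times [product] squared, over 2 times the delivery. The enzyme keeps up until it has fallen by that ratio, when the logarithm reaches 2.77.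

Solving for [product] and dividing by the charge gives 36.3 %. This is the stall yield, the part of the charge converted before the enzyme falls behind dissolution. It comes after 14.0 h, far shorter than the run, so I expect conv near it. The enzyme can take 1.4 µM of product at most, far less than the product made, so I put y_P at conv.

One number is not enough: it says nothing about the solution. Solubility is 23.6 % of the charge, and the two together come to 59.9 %, less than the charge. So I expect solid to remain, and I put y_A at that solubility share.

The forecast gives 38 % for conv and y_P and 23.6 % for y_A, holding that “product kills the enzyme within about a day”. Its product stands 1.7 percentage points above mine.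

This flask gives conv 33.3 %, y_P 33.3 % and y_A 23.6 %, with 43.1 % of the charge still solid at 15.0 d: the forecast holds, and the flask stops with solid unused. With the loss of enzyme to spent catalyst struck out, conv in this flask reaches 100 %. The neighbour flask charged with 3.5 × 10⁻⁷ M of enzyme, a quarter of this charge, has a ratio of 4.01. That turns the stall yield of 36.3 % into 25.7 %, and that neighbour flask gives conv 25.7 %.

The numbers of this flask were drawn at random within sensible limits; what happens was integrated by code.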